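The numbers in the tables are calculated with constants of no real substance; scatter was added.

How far does the midnight flask get by 320 h, and how steeply does the starting rate answer to L and to G?

| flask | L | G | time |
|---|---|---|---|
| winter | 0.120 M | 0.00360 M |  |
| dusk | 0.0480 M | 0.00360 M |  |
| spring | 0.120 M | 0.0110 M |  |
| midnight | 0.120 M | 0.00360 M | 320 h |

- winter run (time / h: [E] / M): 2.1: 0.0040; 4.0: 0.0084; 7.7: 0.0143; 15: 0.0246; 28: 0.0357; 53: 0.0408
- dusk run (time / h: [E] / M): 2.1: 0.0013; 4.0: 0.0024; 7.7: 0.0036; 15: 0.0072; 28: 0.0109; 53: 0.0149
- spring run (time / h: [E] / M): 2.1: 0.0210; 4.0: 0.0349; 7.7: 0.0526; 15: 0.0676; 28: 0.0716; 53: 0.0719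

(readings scatter by 4 × 10⁻⁴ M)

- apparent order in [L] of the starting rate, round the charge of the winter run (the rate where two percent of its L have turned into E) (one fixed amount of E, the same in the runs compared)
- apparent order in [G] of the starting rate, round the charge of the winter run (the rate where two percent of its L have turned into E)
- E in the midnight run at 320 h, as a share of the L charged

- Overall: L -> E, with G as catalyst.
- Constant volume, constant temperature.
- Bound and free are read together.
- An order is taken over about fifteen percent of the charge, up and down.

The midnight flask is charged like the winter run, so you can read its end from the winter tail. Winter makes E at 8.54 × 10⁻⁴ M h⁻¹ between 15 h and 28 h, but at 2.04 × 10⁻⁴ M h⁻¹ between 28 h and 53 h. Those two rates stand 19.0 h apart, so production loses 0.0753 h⁻¹: call this fractional loss per hour the fall rate. If it holds, production at 53 h is 7.95 × 10⁻⁵ M h⁻¹, and the E still to come is that rate over the fall rate, 0.00106 M. Winter's reach is then 0.0419 M. The midnight time lies 20.1 fall times past the last reading, so on this reckoning the midnight flask stands at that reach by then.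

The weak link is the constant fall. Spring, read the same way from 7.7 h to 28 h, falls at 0.187 h⁻¹, faster than winter, with more E standing. But spring also holds more G, so it is an assumption, not a reading, that the fall grows in proportion to E; make it, and put the first reach back in. Scaling from winter's middle reading gives 0.0883 h⁻¹, and the reach becomes 0.0416 M. Your figure for the midnight flask is 34.6 % of the L charged.

The forecast gives orders of 1.2 in L and 1.55 in G, and 37 % for E, between 34.5 % and 41 %, above your figure. Of the stop it says: “this is catalyst death rather than equilibrium”.

The flask gives orders of 1.3 in L and 2.3 in G, the second above the forecast's, and E in the midnight flask at 35.2 % of the L charged.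

    G + L ⇌ GL, settled at all times (13.60 L mol⁻¹)
    GL + L ⇌ GL2, settled at all times (1.400 L mol⁻¹)
    GL2 → E + GL (14.44 h⁻¹)
    G + E → Ja + E (3.924 L mol⁻¹ h⁻¹)
    G + Ze → Ja

Winter's fall rate of 0.0753 h⁻¹ carried the reckoning, and the main reason the midnight flask stops short is the path from G and E to Ja: take it away, and the midnight flask reaches 92.2 % instead of 35.2 %. Spring tests the two rounds using readings up to 28 h and its 0.187 h⁻¹. The reach comes to 0.0720 M, and the spring reading at 53 h is 0.0719 M.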